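Ring A is built from acyclic pieces instead of functionalising a resorcinol. It carries oxygen at C-1 (acetate) and C-3 (free OH), the chain at C-2 between them, and plain C–H at C-4, C-5 and C-6. Unsubstituted vinylketene (C-1, C-4, C-5, C-6) and a chain-bearing silyl ynol ether (C-2, C-3) give exactly this pattern in a Danheiser benzannulation. One operation closes the arene and leaves one oxygen free and the other silylated, so monoacetylation needs no statistical step. The precursors are 1-diazobut-3-en-2-one and 1-(triisopropylsilyloxy)dodec-11-en-1-yne. The terminal alkene of the latter later takes up the ring B aldehyde by linear rhodium hydroacylation.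

Key step: step 3

Remark on the chemistry: the target has no stereocentre and no stereogenic double bond. The two oxygens of the parent 2-alkylresorcinol are equivalent, so it does not matter which one is acetylated, only that exactly one is.

Step 1
Reactants: 1 ethyl undec-10-enoate
Product: 5 1-(triisopropylsilyloxy)dodec-11-en-1-yne, via lithium dibromoenolate 2 (not isolated), via bromolithio carbenoid 3 (not isolated), via lithium ynolate 4 (not isolated)
Conditions: CH2Br2, lithium 2,2,6,6-tetramethylpiperidide (2.2 equiv), THF, −78 °C; n-BuLi, −78 → 25 °C; i-Pr3SiOTf, −78 → 0 °C; Et3N-deactivated silica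
Reagents that add atoms: dibromomethane BrCBr; triisopropylsilyl trifluoromethanesulfonate CC(C)[Si](OS(=O)(=O)C(F)(F)F)(C(C)C)C(C)C
Why: Kowalski ester homologation halted at the ynolate: acylation of LiCHBr2 by the ester and deprotonation give 2, bromine–lithium exchange gives carbenoid 3, whose dec-9-enyl group migrates with loss of LiBr to form 4, and the bulky silyl triflate traps 4 on oxygen, the remote alkene being inert to the lithium bases at these temperatures.

Step 2
Reactants: 6 methyl vinyl ketone
Product: 9 1-diazobut-3-en-2-one, via lithium dienolate 7 (not isolated), via trifluoroacetyl ketone 8 (not isolated)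
Conditions: LiN(SiMe3)2, THF, −78 °C (6 added slowly to the base); CF3CO2CH2CF3, −78 °C; dilute HCl wash; then MsN3, Et3N, H2O (1 equiv), MeCN, 25 °C; product kept cold, dark and in solution
Reagents that add atoms: methanesulfonyl azide CS(=O)(=O)N=[N+]=[N-]; 2,2,2-trifluoroethyl trifluoroacetate O=C(OCC(F)(F)F)C(F)(F)F (its CF3CO group is kept only in 8)
Why: Detrifluoroacetylative diazo transfer: kinetic deprotonation on the methyl side gives 7, a Claisen-type trifluoroacetylation gives the activated diketone 8, and Regitz-type transfer from the sulfonyl azide with loss of the CF3CO group leaves the diazo group at the former methyl carbon, a sequence suited to enones because it avoids diazomethane, which would add across an acryloyl C=C.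

Step 3
Reactants: 5 1-(triisopropylsilyloxy)dodec-11-en-1-yne; 9 1-diazobut-3-en-2-one
Product: 14 2-(dec-9-enyl)-3-(triisopropylsilyloxy)phenol, via vinylketene 10 (not isolated), via vinylcyclobutenone 11 (not isolated), via dienylketene 12 (not isolated), via cyclohexadienone 13 (not isolated)
Conditions: hν (254 nm, low-pressure Hg lamps, quartz), degassed ClCH2CH2Cl, 25 °C, 9 (1.5 equiv) added by syringe pump to 5; then 80 °C in the dark
Reagents that add atoms: none
Why: Light expels N2 from 9 and the vinyl group shifts to the former diazo carbon (photochemical Wolff rearrangement, which already sets the C-4–C-5 bond), and the electrophilic carbonyl carbon of the resulting vinylketene 10 is attacked by the chain-bearing alkyne carbon of 5 in a [2+2] cycloaddition that gives 4-vinylcyclobutenone 11 (C-1–C-2 and C-3–C-4 bonds). Light or the 80 °C stage then opens 11 by a reversible four-electron electrocyclic cleavage of the former ketene C=C bond to dienylketene 12, and because only the isomer with ketene and vinyl termini on the same side of the central C=C can react further, the equilibrium drains through it. Ring A closes by a six-electron disrotatory electrocyclisation of 12 (C-6–C-1 bond) to dienone 13, which enolises irreversibly to 14, so that four of the six ring bonds are new when counted from 9 and three when counted from 10. This is the diazoketone (second-generation) form of the Danheiser benzannulation, in which triisopropylsilyl ynol ethers are established ketenophiles that deliver resorcinol monosilyl ethers. The step needs regioselectivity and chemoselectivity, and both come from oxygen donation into the alkyne, which makes the carbon remote from oxygen the nucleophile (so C-2 with its chain lands between the two oxygenated carbons) and makes the ynol ether far more ketenophilic than the isolated terminal C=C. The only stereocentre formed, C-4 of 11, is racemic and is erased on aromatisation, and slow dosing of 9 keeps both the diazo enone and the polymerisation-prone 10 dilute.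

Step 4
Reactants: 14 2-(dec-9-enyl)-3-(triisopropylsilyloxy)phenol
Product: 15 2-(dec-9-enyl)-3-(triisopropylsilyloxy)phenyl acetate
Conditions: Ac2O, pyridine, DMAP (cat.), CH2Cl2, 0 → 25 °C
Reagents that add atoms: acetic anhydride CC(=O)OC(C)=O
Why: Nucleophile-catalysed O-acylation of the only free hydroxyl, which leaves the aryl silyl ether and the alkene untouched and so fixes the difference between the two ring A oxygens.

Step 5
Reactants: 16 2,4,6-trihydroxybenzaldehyde
Product: 17 2,4-bis(benzyloxy)-6-hydroxybenzaldehyde
Conditions: BnBr (2.05 equiv), K2CO3, DMF, 25 °C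
Reagents that add atoms: benzyl bromide BrCc1ccccc1
Why: Williamson etherification under weak base should stop after two benzylations, because the last ortho-hydroxyl is held in a hydrogen bond to the formyl oxygen and is the least nucleophilic, which leaves exactly the chelating OH that step 6 requires.

Step 6
Reactants: 15 2-(dec-9-enyl)-3-(triisopropylsilyloxy)phenyl acetate; 17 2,4-bis(benzyloxy)-6-hydroxybenzaldehyde
Product: 18 2-{11-[2,4-bis(benzyloxy)-6-hydroxyphenyl]-11-oxoundecyl}-3-(triisopropylsilyloxy)phenyl acetate
Conditions: [Rh(cod)OMe]2 (2.5 mol %), BINOL-derived N,N-bis(1-phenylethyl)phosphoramidite (10 mol %), ClCH2CH2Cl, 70 °C, no added base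
Reagents that add atoms: none
Why: Chelation-assisted intermolecular alkene hydroacylation of a salicylaldehyde: the rhodium phenoxide formed from the methoxide precatalyst inserts into the formyl C–H, the five-membered acyl-rhodium chelate resists decarbonylation, the bulky monodentate ligand steers hydrometallation of the 1-alkene to the linear alkyl before reductive elimination to the n-alkyl aryl ketone, and the base-free medium spares the aryl acetate.

Step 7
Reactants: 18 2-{11-[2,4-bis(benzyloxy)-6-hydroxyphenyl]-11-oxoundecyl}-3-(triisopropylsilyloxy)phenyl acetate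
Product: 19 2-{11-[2,4-bis(benzyloxy)-6-hydroxyphenyl]-11-oxoundecyl}-3-hydroxyphenyl acetate
Conditions: HF·pyridine, THF/pyridine, 0 → 25 °C (polyethylene flask); pH 7 buffer work-up
Reagents that add atoms: none
Why: Fluoride-driven Si–O cleavage in a mildly acidic medium releases the phenol in protonated form, so no phenoxide arises that could take over or lose the acetyl group, while benzyl ethers and ketone are inert.

Step 8
Reactants: 19 2-{11-[2,4-bis(benzyloxy)-6-hydroxyphenyl]-11-oxoundecyl}-3-hydroxyphenyl acetate
Product: 20 3-hydroxy-2-[11-oxo-11-(2,4,6-trihydroxyphenyl)undecyl]phenyl acetate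
Conditions: H2 (1 atm), Pd/C (10 wt %), EtOAc, 25 °C
Reagents that add atoms: none
Why: Neutral heterogeneous hydrogenolysis of the two aryl benzyl ethers, in which the aryl acetate is inert and the ketone, deactivated by three donor oxygens and by hydrogen bonding, should resist reduction at 1 atm, so that filtration and evaporation should deliver the target.

Compound list
1 | ethyl undec-10-enoate | C=CCCCCCCCCC(=O)OCC | starting material
2 | lithium 1,1-dibromododeca-1,11-dien-2-olate | C=CCCCCCCCCC([O-])=C(Br)Br.[Li+] | intermediate
3 | lithium 1-bromo-1-lithiododeca-1,11-dien-2-olate | C=CCCCCCCCCC([O-])=C([Li])Br.[Li+] | intermediate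
4 | lithium dodec-11-en-1-yn-1-olate | C=CCCCCCCCCC#C[O-].[Li+] | intermediate
5 | 1-(triisopropylsilyloxy)dodec-11-en-1-yne | C=CCCCCCCCCC#CO[Si](C(C)C)(C(C)C)C(C)C | intermediate
6 | methyl vinyl ketone (but-3-en-2-one) | C=CC(C)=O | starting material
7 | lithium buta-1,3-dien-2-olate | C=CC([O-])=C.[Li+] | intermediate
8 | 1,1,1-trifluorohex-5-ene-2,4-dione | C=CC(=O)CC(=O)C(F)(F)F | intermediate
9 | 1-diazobut-3-en-2-one | C=CC(=O)C=[N+]=[N-] | intermediate
10 | buta-1,3-dien-1-one (vinylketene) | C=CC=C=O | intermediate
11 | 2-(dec-9-enyl)-4-ethenyl-3-(triisopropylsilyloxy)cyclobut-2-en-1-one (racemic) | C=CCCCCCCCCC1=C(O[Si](C(C)C)(C(C)C)C(C)C)C(C=C)C1=O | intermediate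
12 | (3E)-2-(dec-9-enyl)-3-(triisopropylsilyloxy)hexa-1,3,5-trien-1-one (ketene and vinyl termini cis) | C=C/C=C(O[Si](C(C)C)(C(C)C)C(C)C)\C(CCCCCCCCC=C)=C=O | intermediate
13 | 2-(dec-9-enyl)-3-(triisopropylsilyloxy)cyclohexa-2,4-dien-1-one | C=CCCCCCCCCC1=C(O[Si](C(C)C)(C(C)C)C(C)C)C=CCC1=O | intermediate
14 | 2-(dec-9-enyl)-3-(triisopropylsilyloxy)phenol | C=CCCCCCCCCc1c(O)cccc1O[Si](C(C)C)(C(C)C)C(C)C | intermediate
15 | 2-(dec-9-enyl)-3-(triisopropylsilyloxy)phenyl acetate | C=CCCCCCCCCc1c(OC(C)=O)cccc1O[Si](C(C)C)(C(C)C)C(C)C | intermediate
16 | 2,4,6-trihydroxybenzaldehyde | O=Cc1c(O)cc(O)cc1O | starting material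
17 | 2,4-bis(benzyloxy)-6-hydroxybenzaldehyde | O=Cc1c(O)cc(OCc2ccccc2)cc1OCc1ccccc1 | intermediate
18 | 2-{11-[2,4-bis(benzyloxy)-6-hydroxyphenyl]-11-oxoundecyl}-3-(triisopropylsilyloxy)phenyl acetate | CC(=O)Oc1cccc(O[Si](C(C)C)(C(C)C)C(C)C)c1CCCCCCCCCCC(=O)c1c(O)cc(OCc2ccccc2)cc1OCc1ccccc1 | intermediate
19 | 2-{11-[2,4-bis(benzyloxy)-6-hydroxyphenyl]-11-oxoundecyl}-3-hydroxyphenyl acetate | CC(=O)Oc1cccc(O)c1CCCCCCCCCCC(=O)c1c(O)cc(OCc2ccccc2)cc1OCc1ccccc1 | intermediate
20 | 3-hydroxy-2-[11-oxo-11-(2,4,6-trihydroxyphenyl)undecyl]phenyl acetate (CNP0111377.0) | CC(=O)Oc1cccc(O)c1CCCCCCCCCCC(=O)c1c(O)cc(O)cc1O | target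

Total step count: 8. Longest linear sequence: 6 steps (steps 1, 3, 4, 6, 7, 8, from 1).

Steps most likely to fail

Step 3.
- **What may go wrong:** Three processes may outrun the wanted [2+2] capture: oligomerisation of the unsubstituted vinylketene, dipolar self-addition of the diazo enone before it is photolysed, and acylation of the freshly formed phenol by surplus ketene.
- **Fallback:** Ring A is taken from the aromatic pool instead of being built. This path gives up 5 and 9, so it sets out from no numbered compound but from two commercial ones, and it comes back at 14.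
- 1,3-Bis(methoxymethoxy)benzene F1 is lithiated at C-2 between its two directing groups (n-BuLi, THF, 0 °C, directed ortho-metalation). Alkylation with 10-bromodec-1-ene F2 gives 2-(dec-9-enyl)-1,3-bis(methoxymethoxy)benzene F3.
- HCl in MeOH then frees 2-(dec-9-enyl)benzene-1,3-diol F4. One equivalent of i-Pr3SiCl with imidazole in DMF gives 14 by statistical monosilylation, with under- and over-silylated material recycled.
- The price is the loss of the built-in differentiation of the two oxygens.

Step 2.
- **What may go wrong:** Supply may be limited by anionic polymerisation of the enone during enolisation, by conjugate addition of amine or sulfonamide to the vinyl diketone, and by decay of the small, volatile diazo enone on concentration.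
- **Fallback:** The diazo compound is dispensed with and the same ketene is released thermally and reversibly, which keeps its stationary concentration very low. This path sets out from 5 and comes back at 14.
- Commercial 3-oxocyclobutane-1-carboxylic acid F5 undergoes Hunsdiecker-type bromodecarboxylation (HgO, Br2, CH2Cl2, reflux) to 3-bromocyclobutan-1-one F6. Bu3N then eliminates HBr to give cyclobut-2-en-1-one F7.
- Heating F7 with 5 in toluene at 80 °C opens the four-membered ring to 10. This then runs through 11, 12 and 13 to 14, the first-generation form of the same benzannulation.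

Step 6.
- **What may go wrong:** Four processes may erode the coupling: decarbonylation of the acyl-rhodium hydride, chain-walking of the terminal alkene to unreactive internal positions, branched insertion, or acetyl transfer to the phenol of the aldehyde.
- **Fallback:** Cross-metathesis with an aryl vinyl ketone followed by hydrogenation gives the same carbon count. This path sets out from 15 and 16 and comes back at 20.
- Exhaustive benzylation of 16 (BnBr, K2CO3, DMF, 60 °C) gives 2,4,6-tris(benzyloxy)benzaldehyde F8. CH2=CHMgBr in THF at 0 °C gives racemic 1-[2,4,6-tris(benzyloxy)phenyl]prop-2-en-1-ol F9, and MnO2 in CH2Cl2 gives 1-[2,4,6-tris(benzyloxy)phenyl]prop-2-en-1-one F10.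
- Cross-metathesis of 15 with F10 (second-generation Grubbs catalyst, CH2Cl2, 40 °C) gives 2-{(9E)-11-oxo-11-[2,4,6-tris(benzyloxy)phenyl]undec-9-enyl}-3-(triisopropylsilyloxy)phenyl acetate F11.
- HF·pyridine gives 3-hydroxy-2-{(9E)-11-oxo-11-[2,4,6-tris(benzyloxy)phenyl]undec-9-enyl}phenyl acetate F12. H2 over Pd/C in EtOAc then saturates the enone C=C and cleaves all three benzyl ethers to give 20.

Further compounds
F1 | step 3 | 1,3-bis(methoxymethoxy)benzene | COCOc1cccc(OCOC)c1
F2 | step 3 | 10-bromodec-1-ene | C=CCCCCCCCCBr
F3 | step 3 | 2-(dec-9-enyl)-1,3-bis(methoxymethoxy)benzene | C=CCCCCCCCCc1c(OCOC)cccc1OCOC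
F4 | step 3 | 2-(dec-9-enyl)benzene-1,3-diol | C=CCCCCCCCCc1c(O)cccc1O
F5 | step 2 | 3-oxocyclobutane-1-carboxylic acid | O=C1CC(C(=O)O)C1
F6 | step 2 | 3-bromocyclobutan-1-one | O=C1CC(Br)C1
F7 | step 2 | cyclobut-2-en-1-one | O=C1C=CC1
F8 | step 6 | 2,4,6-tris(benzyloxy)benzaldehyde | O=Cc1c(OCc2ccccc2)cc(OCc2ccccc2)cc1OCc1ccccc1
F9 | step 6 | 1-[2,4,6-tris(benzyloxy)phenyl]prop-2-en-1-ol (racemic) | C=CC(O)c1c(OCc2ccccc2)cc(OCc2ccccc2)cc1OCc1ccccc1
F10 | step 6 | 1-[2,4,6-tris(benzyloxy)phenyl]prop-2-en-1-one | C=CC(=O)c1c(OCc2ccccc2)cc(OCc2ccccc2)cc1OCc1ccccc1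
F11 | step 6 | 2-{(9E)-11-oxo-11-[2,4,6-tris(benzyloxy)phenyl]undec-9-enyl}-3-(triisopropylsilyloxy)phenyl acetate | CC(=O)Oc1cccc(O[Si](C(C)C)(C(C)C)C(C)C)c1CCCCCCCC/C=C/C(=O)c1c(OCc2ccccc2)cc(OCc2ccccc2)cc1OCc1ccccc1
F12 | step 6 | 3-hydroxy-2-{(9E)-11-oxo-11-[2,4,6-tris(benzyloxy)phenyl]undec-9-enyl}phenyl acetate | CC(=O)Oc1cccc(O)c1CCCCCCCC/C=C/C(=O)c1c(OCc2ccccc2)cc(OCc2ccccc2)cc1OCc1ccccc1
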